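The target read 100.4% at the end of Tuesday's run, on the same reagent charge as your flask. So the open question for your flask is whether it has stopped.

| flask | substrate | reagent | initiator | remark | time |
|---|---|---|---|---|---|
| Tuesday's | 1 mM | 1.5 equiv | 14 mol% | run made earlier |  |
| Sunday's | 1 mM | 1.5 equiv | 22 mol% | run made earlier |  |
| flask | 1.0 mM | 1.50 equiv | 9.8 mol% |  | 2.5 min |

| run | time / s | substrate / % | target / % |
|---|---|---|---|
| Tuesday's | 10.0 | 41.1 | 58.0 |
| Tuesday's | 20.0 | 16.7 | 83.3 |
| Tuesday's | 50.0 | 0.3 | 99.7 |
| Tuesday's | 120 | 0.5 | 100.4 |
| Sunday's | 30.0 | 0.7 | 99.0 |
| Sunday's | 60.0 | 0.1 | 101.0 |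
| Sunday's | 90.0 | 1.2 | 100.6 |
| Sunday's | 120 | 0 | 99.1 |

(standard deviation of a reading: 0.5 percentage points)

* at 2.5 min, what has stopped the reaction, if anything has (it is still moving / all of the substrate has reacted / the reagent has run out first / forward and back rates have come level)
* how much of the substrate has reacted by 2.5 min
* how much target there is at 2.5 min, in percent of the substrate charged

- the reaction counts as stopped when no species that holds the substrate changes by six tenths of a point or more over the second half of the time

The flask has stopped if substrate moves less than 0.6 points over the second half of the time. So substrate at half time must lie below that. I fold the givens into one number, D: the natural-log falls of substrate in the first half of the time. I take the late rate of Tuesday's run and scale it in proportion to loading, which is my assumption.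

k, Tuesday's late reading = 0.116 s⁻¹

D = k × loading ratio × half the time = 6.10

Gate: ln(charge over that change) = 5.12

c(substrate) at half time, over its charge = exp(−D) = 0.224%

D clears the gate, so I say the substrate has fully reacted. Is one number enough? Scaled to Sunday's run, it gives 0.418% at 30.0 s against a reading of 0.7%. But the rate from Tuesday's earlier reading at 20.0 s brings D to 4.70, below the gate, so my call is a close one.

The forecast differs on the stop: it is still moving, “though nearly finished”, with conversion 99.9% and target 99.8%.

The flask gives: all of the substrate has reacted, conversion 100%, target >99.9%.

    substrate + second chain carrier → by-product + first chain carrier (k = 77000 M⁻¹ s⁻¹)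
    2 second chain carrier → ended chains (k = 1.60 × 10⁶ M⁻¹ s⁻¹)
    substrate + initiating radical → capped initiator + first chain carrier (k = 5.30 × 10⁵ M⁻¹ s⁻¹)
    reagent + first chain carrier ⇌ target + second chain carrier (K = 16.0, k = 55000 M⁻¹ s⁻¹)
    initiator → 2 initiating radical (k = 0.0150 s⁻¹)

In this flask, D reckoned 0.224% substrate at 1.25 min, and 0% stands there. Half the turnover of the target-forming step is done by 0.161 min, earlier than the 0.77 min half-life of the initiator by its own breakdown alone. At 2.50 min, substrate stands at 0%, less than the 33% of reagent left. D as reckoned holds no reagent charge, so the neighbour flask with 0.600 equiv of reagent carries the same D of 6.10, yet at 2.50 min there reagent, the limiting reagent, is at 0%, first chain carrier at 14.8%, substrate at 25% and target at 60.0%.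

The earlier runs and the new flask were generated by integration for an exercise; noise was put on by code.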